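**Assumptions (one line each)**
- Kuwanon C has no stereocentres, so "the single enantiomer" is moot and nothing needs to be set or preserved. The prenyl C=CMe2 units have no E/Z issue.
- Compounds are numbered in order of first appearance, including the commercial reagents that donate atoms to products.
- MOMCl is expected to protect the 4- and 6-OH groups of compound 1 and leave the chelated 2-OH free, as it does for 2,4,6-trihydroxyacetophenone. Tris-MOM and mono-MOM by-products are separated.

## Retrosynthetic overview
1. Kuwanon C comes from global MOM removal of a tetra-MOM 3,8-diprenylflavone (16).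
2. Key disconnection: the pyranone ring and the C3-prenyl group form together in one Pd(0)-catalysed 6-endo oxa-Michael/prenylation cascade of an o-hydroxyaryl ynone (14). This replaces the chalcone/Baker–Venkataraman route followed by C3 prenylation.
3. Ynone 14 comes from an A-ring aldehyde (8) plus a B-ring lithium acetylide (12), then oxidation. The B ring is attached before the C ring is closed.
4. The 8-prenyl group is placed regiospecifically on the A ring: O-allylation, aromatic Claisen rearrangement into the only free ortho position, then cross-metathesis to the prenyl group. Only the future O1 phenol stays free.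
5. Order of ring formation: A-ring substitution (prenyl), then the B ring is attached via the alkyne, then the C ring and C3-prenyl form in one step.

## Route

**Step 1**
Reactants: 1 (2,4,6-trihydroxybenzaldehyde); 2 (chloromethyl methyl ether, MOMCl)
Product: 3 (2-hydroxy-4,6-bis(methoxymethoxy)benzaldehyde)
Conditions: MOMCl (2.2 equiv), i-Pr2NEt, DMF/CH2Cl2, 0 °C → rt
Reagents that add atoms: MOMCl, COCCl
Why: The 4-OH is most acidic and one of the two equivalent chelated OH groups is also protected, leaving one H-bonded 2-OH. This is MOM-ether formation (phenol protection).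

**Step 2**
Reactants: 3; 4 (allyl bromide)
Product: 5 (2-allyloxy-4,6-bis(methoxymethoxy)benzaldehyde)
Conditions: allyl bromide (1.5 equiv), K2CO3, acetone, reflux
Reagents that add atoms: allyl bromide, C=CCBr
Why: Williamson O-allylation of the only free phenol.

**Step 3**
Reactants: 5
Product: 6 (3-allyl-2-hydroxy-4,6-bis(methoxymethoxy)benzaldehyde)
Conditions: PhNEt2, 200 °C (microwave), 1 h
Reagents that add atoms: none
Why: The aromatic Claisen [3,3] rearrangement can only go to C3, because the other ortho position carries the CHO. This fixes the prenyl carbon next to the future O1, i.e. C8 of the flavone.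

**Step 4**
Reactants: 6; 7 (2-methyl-2-butene)
Product: 8 (2-hydroxy-3-prenyl-4,6-bis(methoxymethoxy)benzaldehyde)
Conditions: Hoveyda–Grubbs II (5 mol %), 1,4-benzoquinone (10 mol %), 2-methyl-2-butene (20 equiv), CH2Cl2, 40 °C
Reagents that add atoms: 2-methyl-2-butene, CC=C(C)C
Why: Olefin cross-metathesis converts the terminal allyl group to the prenyl group, driven by loss of propene. Benzoquinone suppresses Ru–H isomerisation of the allyl group to a propenyl group. The free phenol, aldehyde and MOM groups are tolerated.

**Step 5**
Reactants: 9 (2,4-dihydroxybenzaldehyde); 2 (MOMCl)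
Product: 10 (2,4-bis(methoxymethoxy)benzaldehyde)
Conditions: NaH (2.5 equiv), MOMCl (2.5 equiv), DMF, 0 °C → rt
Reagents that add atoms: MOMCl, COCCl
Why: Double MOM protection of the B-ring phenols so they cannot add to the ynone.

**Step 6**
Reactants: 10; 11 (Ohira–Bestmann reagent, dimethyl (1-diazo-2-oxopropyl)phosphonate)
Product: 12 (1-ethynyl-2,4-bis(methoxymethoxy)benzene)
Conditions: 11 (1.5 equiv), K2CO3, MeOH, rt
Reagents that add atoms: Ohira–Bestmann reagent, CC(=O)C(=[N+]=[N-])P(=O)(OC)OC
Why: Seyferth–Gilbert homologation under Ohira–Bestmann conditions. The conditions are mild and the MOM ethers are base-stable.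

**Step 7**
Reactants: 8; 12
Product: 13 (1-[2-hydroxy-3-prenyl-4,6-bis(MOMO)phenyl]-3-[2,4-bis(MOMO)phenyl]prop-2-yn-1-ol)
Conditions: 12 (3 equiv), n-BuLi (3 equiv), THF, −78 °C; add 8; −78 → 0 °C
Reagents that add atoms: none (12 is the reactant; n-BuLi only deprotonates)
Why: 1,2-addition of a lithium acetylide to the aldehyde. The first equivalent deprotonates the phenol, so excess acetylide is used.

**Step 8**
Reactants: 13
Product: 14 (1-[2-hydroxy-3-prenyl-4,6-bis(MOMO)phenyl]-3-[2,4-bis(MOMO)phenyl]prop-2-yn-1-one)
Conditions: activated MnO2 (10 equiv), CH2Cl2, rt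
Reagents that add atoms: none
Why: Chemoselective oxidation of the propargylic/benzylic alcohol to the ynone. The prenyl alkenes and the chelated phenol are untouched, and the H-bonded o-hydroxyaryl ynone does not cyclise without base.

**Step 9 (key step)**
Reactants: 14; 15 (prenyl bromide, 1-bromo-3-methylbut-2-ene)
Product: 16 (2-[2,4-bis(MOMO)phenyl]-5,7-bis(MOMO)-3,8-diprenylchromen-4-one)
Conditions: prenyl bromide (3 equiv), Pd(PPh3)4 (10 mol %), NaHCO3, MeCN, 50 °C
Reagents that add atoms: prenyl bromide, CC(C)=CCBr
Why: Proposed new method: Pd(0) and prenyl bromide give (η3-prenyl)PdBr, which activates the ynone alkyne. The phenol (as phenoxide or phenol/NaHCO3) attacks anti in a 6-endo-dig oxa-Michael fashion to give the 2-aryl vinyl-Pd species. C–C reductive elimination with the allyl ligand then delivers the linear C3-prenyl group. This extends Cacchi's Pd-catalysed cyclisation/allylation of 2-alkynylphenols (benzofurans) to 6-endo ynone cyclisation, and the weak base is chosen to suppress uncatalysed cycloisomerisation to the 3-H flavone. No stereocentre is formed.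

**Step 10**
Reactants: 16
Product: 17 (Kuwanon C)
Conditions: conc. HCl (cat.), MeOH/THF 1:1, 45 °C
Reagents that add atoms: none
Why: Acid-catalysed hydrolysis of the four aryl MOM acetals. The mild acid and moderate temperature avoid cyclisation of the 7-OH onto the 8-prenyl alkene (chroman formation).

## Compound list
1 | 2,4,6-trihydroxybenzaldehyde | O=Cc1c(O)cc(O)cc1O | starting material
2 | chloromethyl methyl ether (MOMCl) | COCCl | starting material (reagent)
3 | 2-hydroxy-4,6-bis(methoxymethoxy)benzaldehyde | O=Cc1c(O)cc(OCOC)cc1OCOC | intermediate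
4 | allyl bromide | C=CCBr | starting material (reagent)
5 | 2-allyloxy-4,6-bis(methoxymethoxy)benzaldehyde | O=Cc1c(OCC=C)cc(OCOC)cc1OCOC | intermediate
6 | 3-allyl-2-hydroxy-4,6-bis(methoxymethoxy)benzaldehyde | O=Cc1c(O)c(CC=C)c(OCOC)cc1OCOC | intermediate
7 | 2-methyl-2-butene | CC=C(C)C | starting material (reagent)
8 | 2-hydroxy-3-prenyl-4,6-bis(methoxymethoxy)benzaldehyde | O=Cc1c(O)c(CC=C(C)C)c(OCOC)cc1OCOC | intermediate
9 | 2,4-dihydroxybenzaldehyde | O=Cc1ccc(O)cc1O | starting material
10 | 2,4-bis(methoxymethoxy)benzaldehyde | O=Cc1ccc(OCOC)cc1OCOC | intermediate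
11 | dimethyl (1-diazo-2-oxopropyl)phosphonate | CC(=O)C(=[N+]=[N-])P(=O)(OC)OC | starting material (reagent)
12 | 1-ethynyl-2,4-bis(methoxymethoxy)benzene | C#Cc1ccc(OCOC)cc1OCOC | intermediate
13 | propargylic alcohol (diaryl, tetra-MOM, 3-prenyl, free 2-OH) | OC(C#Cc1ccc(OCOC)cc1OCOC)c1c(O)c(CC=C(C)C)c(OCOC)cc1OCOC | intermediate
14 | o-hydroxyaryl ynone | O=C(C#Cc1ccc(OCOC)cc1OCOC)c1c(O)c(CC=C(C)C)c(OCOC)cc1OCOC | intermediate
15 | prenyl bromide | CC(C)=CCBr | starting material (reagent)
16 | tetra-MOM-3,8-diprenylflavone | CC(C)=CCc1c(-c2ccc(OCOC)cc2OCOC)oc2c(CC=C(C)C)c(OCOC)cc(OCOC)c2c1=O | intermediate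
17 | Kuwanon C (achiral) | CC(C)=CCc1c(-c2ccc(O)cc2O)oc2c(CC=C(C)C)c(O)cc(O)c2c1=O | target

## Totals
- Total steps: 10.
- Longest linear sequence: 8 steps (1 → 3 → 5 → 6 → 8 → 13 → 14 → 16 → 17).

## Three steps most likely to fail
1. **Step 9 (Pd oxa-Michael/prenylation).**
   - Risks: uncatalysed cycloisomerisation to the 3-H flavone, O-prenylation of the phenol, reverse-prenyl (1,1-dimethylallyl) coupling, and steric hindrance at C3.
   - Fallback: cyclise ynone 14 with ICl or I2 to give the 3-iodoflavone, then install the prenyl group by Pd-catalysed Stille coupling with prenyl-SnBu3 or Negishi coupling with prenylzinc bromide. This is a two-step, different C–C bond-forming approach.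
2. **Step 7 (acetylide addition to a hindered, electron-rich salicylaldehyde phenoxide).**
   - Risks: poor electrophilicity of the lithium phenoxide aldehyde, and low conversion.
   - Fallback: oxidise aldehyde 8 to the benzoic acid (Pinnick) and convert it to the Weinreb amide, then add lithium acetylide 12 to give ynone 14 directly. This skips the alcohol/oxidation pair and changes the bond-forming mode.
3. **Step 10 (global MOM removal).**
   - Risks: acid-promoted cyclisation of the 7-OH onto the 8-prenyl alkene to a chroman, or prenyl migration.
   - Fallback: redo the sequence with SEM ethers (SEMCl in steps 1 and 5 in place of MOMCl). Remove them at the end with fluoride or MgBr2 under non-protic-acid conditions.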